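The flavone is cut at the pyranone ring C into three pieces: a ring-A iodophenol (carried as its acetate), carbon monoxide and a ring-B arylacetylene. One palladium-catalysed operation joins them: CO becomes C4, bonded to C4a and C3, and the unmasked phenol oxygen then closes O1–C2. The step exploits two features: C4 is a lone carbonyl carbon bridging C4a and C3, and ring A is fully substituted, so its phenol precursor has a single C–H, ortho to the oxygen that becomes O1, where iodine can only go. The precursor is 2-iodo-3,4,5,6-tetramethoxyphenyl acetate. A final chelation-controlled cleavage of the 5-OMe gives the target.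

Key step: step 4

Remark: the target has no stereocentre and is achiral, so no enantiomer has to be selected and every step is stereochemically silent.

Step 1
Reactants: 1 1,2,3,4-tetramethoxybenzene
Product: 4 2,3,4,5-tetramethoxyphenol, via aryllithium 2 (not isolated), via borate complex 3 (not isolated)
Conditions: n-BuLi, TMEDA, THF, 0 °C; B(OMe)3, −78 °C → rt; AcOH, 30% aq. H2O2, 0 °C → rt
Reagents that add atoms: hydrogen peroxide, OO
Why: Directed ortho-metalation by a methoxy group can reach only the two symmetry-equivalent ring C–H positions of 1, so a single aryllithium should form, and borate trapping followed by peroxide oxidation (1,2-shift of the aryl group from boron to oxygen) is the standard lithiation–borylation–oxidation route to a phenol.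

Step 2
Reactants: 4 2,3,4,5-tetramethoxyphenol
Product: 6 2-iodo-3,4,5,6-tetramethoxyphenyl acetate, via iodophenol 5 (not isolated)
Conditions: NIS (1.0 equiv), MeCN, 0 °C, dark; then pyridine, Ac2O, DMAP (cat.), rt
Reagents that add atoms: N-iodosuccinimide, O=C1CCC(=O)N1I; acetic anhydride, CC(=O)OC(C)=O
Why: Electrophilic aromatic iodination of the activated phenol has only one ring C–H to attack (ortho to OH), so the position of iodine is fixed, and DMAP-catalysed O-acetylation in the same flask caps the air-sensitive iodophenol as a stable ester.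

Step 3
Reactants: 7 2,4,5-trimethoxybenzaldehyde
Product: 9 1-ethynyl-2,4,5-trimethoxybenzene, via diazoalkene 8 (not isolated)
Conditions: dimethyl (1-diazo-2-oxopropyl)phosphonate (1.3 equiv), K2CO3, MeOH, 0 °C → rt
Reagents that add atoms: dimethyl (1-diazo-2-oxopropyl)phosphonate, CC(=O)C(=[N+]=[N-])P(=O)(OC)OC
Why: In this Seyferth–Gilbert homologation (Ohira–Bestmann variant), methanolysis releases the diazomethylphosphonate anion, its Horner–Wadsworth–Emmons-type addition–elimination on the non-enolisable aldehyde gives the diazoalkene, and loss of N2 with a 1,2-hydrogen shift should give the terminal alkyne under conditions that leave aryl methyl ethers untouched.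

Step 4
Reactants: 6 2-iodo-3,4,5,6-tetramethoxyphenyl acetate; 9 1-ethynyl-2,4,5-trimethoxybenzene (1.3 equiv); 10 carbon monoxide
Product: 14 5,6,7,8-tetramethoxy-2-(2,4,5-trimethoxyphenyl)-4H-chromen-4-one, via acetoxy ynone 11 (not isolated), via hydroxy ynone 12 (not isolated), via enaminone 13 (not isolated)
Conditions: PdCl2(PPh3)2 (5 mol %), dppp (5 mol %), thiourea (5 mol %), Et2NH, DBU (1.5 equiv), CO (1 atm), 40 °C
Reagents that add atoms: none
Why: Pd(0) inserts into the C–I bond of 6, CO migrates in to give the aroyl–palladium species, and amine-assisted transfer of the alkynyl group of 9 followed by reductive elimination forms C4a–C4 and C4–C3 in ynone 11. Et2NH and DBU then remove the acetyl group (12), Et2NH adds to the ynone β-carbon to give enaminone 13, and the phenol oxygen attacks that carbon (C2) and expels the amine, so the pyranone ring closes through the O1–C2 bond in a formally 6-endo-dig mode (6-endo-trig addition–elimination on 13). The closest known reaction type is the palladium-catalysed carbonylative Sonogashira annulation of o-iodophenols and their acetates with terminal arylacetylenes to flavones. The step needs carbonylative over direct alkynylation and six- over five-membered closure: the first should be secured by the CO atmosphere, the absence of copper, the donor-rich aryl–palladium bond that favours migratory insertion, and the acetate, which keeps a phenoxide from forming before the C–C bonds are made; the second by the enaminone, whose only electrophilic carbon is C2, made more cation-stabilising still by the trimethoxyphenyl ring. No stereocentre is formed, because the product is planar and achiral.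

Step 5
Reactants: 14 5,6,7,8-tetramethoxy-2-(2,4,5-trimethoxyphenyl)-4H-chromen-4-one
Product: 16 Agehoustin E (5-hydroxy-6,7,8-trimethoxy-2-(2,4,5-trimethoxyphenyl)-4H-chromen-4-one), via boron chelate 15 (not isolated)
Conditions: BCl3 (1.5 equiv), CH2Cl2, −78 → 0 °C; then H2O
Reagents that add atoms: none
Why: In this chelation-controlled Lewis-acid ether cleavage, BCl3 is held between the C4 carbonyl oxygen and the peri 5-OMe in a six-membered chelate, chloride removes that methyl group as chloromethane, and the six methoxy groups that cannot chelate with the carbonyl should survive at low temperature before water releases the hydrogen-bonded 5-OH.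

Compound list
1 | 1,2,3,4-tetramethoxybenzene | COc1ccc(OC)c(OC)c1OC | starting material
2 | (2,3,4,5-tetramethoxyphenyl)lithium | [Li]c1cc(OC)c(OC)c(OC)c1OC | intermediate
3 | lithium trimethoxy(2,3,4,5-tetramethoxyphenyl)borate | [Li+].CO[B-](OC)(OC)c1cc(OC)c(OC)c(OC)c1OC | intermediate
4 | 2,3,4,5-tetramethoxyphenol | Oc1cc(OC)c(OC)c(OC)c1OC | intermediate
5 | 2-iodo-3,4,5,6-tetramethoxyphenol | Oc1c(I)c(OC)c(OC)c(OC)c1OC | intermediate
6 | 2-iodo-3,4,5,6-tetramethoxyphenyl acetate | CC(=O)Oc1c(I)c(OC)c(OC)c(OC)c1OC | intermediate
7 | 2,4,5-trimethoxybenzaldehyde | COc1cc(OC)c(C=O)cc1OC | starting material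
8 | 1-(2-diazoethenyl)-2,4,5-trimethoxybenzene | COc1cc(OC)c(C=C=[N+]=[N-])cc1OC | intermediate
9 | 1-ethynyl-2,4,5-trimethoxybenzene | C#Cc1cc(OC)c(OC)cc1OC | intermediate
10 | carbon monoxide | [C-]#[O+] | starting material
11 | 3,4,5,6-tetramethoxy-2-[3-(2,4,5-trimethoxyphenyl)prop-2-ynoyl]phenyl acetate | CC(=O)Oc1c(C(=O)C#Cc2cc(OC)c(OC)cc2OC)c(OC)c(OC)c(OC)c1OC | intermediate
12 | 1-(2-hydroxy-3,4,5,6-tetramethoxyphenyl)-3-(2,4,5-trimethoxyphenyl)prop-2-yn-1-one | Oc1c(C(=O)C#Cc2cc(OC)c(OC)cc2OC)c(OC)c(OC)c(OC)c1OC | intermediate
13 | (E)-3-(diethylamino)-1-(2-hydroxy-3,4,5,6-tetramethoxyphenyl)-3-(2,4,5-trimethoxyphenyl)prop-2-en-1-one (the alkene geometry has no consequence for ring closure) | CCN(CC)/C(=C/C(=O)c1c(O)c(OC)c(OC)c(OC)c1OC)c1cc(OC)c(OC)cc1OC | intermediate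
14 | 5,6,7,8-tetramethoxy-2-(2,4,5-trimethoxyphenyl)-4H-chromen-4-one | COc1cc(OC)c(-c2cc(=O)c3c(OC)c(OC)c(OC)c(OC)c3o2)cc1OC | intermediate
15 | 5-(dichloroboryloxy)-6,7,8-trimethoxy-2-(2,4,5-trimethoxyphenyl)-4H-chromen-4-one (boron also coordinated by the C4 carbonyl oxygen) | COc1cc(OC)c(-c2cc(=O)c3c(OB(Cl)Cl)c(OC)c(OC)c(OC)c3o2)cc1OC | intermediate
16 | Agehoustin E, 5-hydroxy-6,7,8-trimethoxy-2-(2,4,5-trimethoxyphenyl)-4H-chromen-4-one | COc1cc(OC)c(-c2cc(=O)c3c(O)c(OC)c(OC)c(OC)c3o2)cc1OC | target

Total step count: 5 steps.
Longest linear sequence: 4 steps (steps 1, 2, 4 and 5); step 3 is a one-step side branch.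

Steps most likely to fail

Step 4. Transfer of the alkynyl group to the crowded, doubly ortho-substituted aroyl–palladium intermediate may be slower than its capture by diethylamine or than reduction of the aryl–palladium species. Early loss of the acetyl group may also open the non-carbonylative coupling path. The fallback is the classical chalcone route, which sets out from phenol 4 and aldehyde 7. Fries-type C-acetylation of 4 at its only free ring position (AcOH, BF3·OEt2, 80 °C) should give 1-(2-hydroxy-3,4,5,6-tetramethoxyphenyl)ethanone F1. Claisen–Schmidt condensation of F1 with 7 (KOH, EtOH, rt) should give (E)-1-(2-hydroxy-3,4,5,6-tetramethoxyphenyl)-3-(2,4,5-trimethoxyphenyl)prop-2-en-1-one F2. Oxidative cyclisation of F2 (I2 cat., DMSO, 130 °C) comes back to the route at flavone 14.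

Step 2. The very electron-rich phenol may be oxidised by the iodinating agent, with oxidative loss of a methyl group, faster than it is substituted. The fallback replaces electrophilic substitution by directed metalation and sets out from phenol 4. Protection (MOMCl, i-Pr2NEt, CH2Cl2) should give 1,2,3,4-tetramethoxy-5-(methoxymethoxy)benzene F3. Lithiation of its only ring C–H, flanked by the OMOM and OMe groups (n-BuLi, THF, 0 °C), and an iodine quench at −78 °C should give 1-iodo-2,3,4,5-tetramethoxy-6-(methoxymethoxy)benzene F4. Acidic methanolysis (HCl, MeOH, 40 °C) comes back to the route at iodophenol 5, which is then acetylated as in the second stage of step 2 to reach 6.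

Step 3. Addition of the diazophosphonate anion to the strongly donor-substituted, poorly electrophilic aldehyde may be slower than base-induced decomposition of the reagent, leaving the conversion incomplete. The fallback is a Corey–Fuchs sequence from aldehyde 7. CBr4 and PPh3 (CH2Cl2, 0 °C) should give 1-(2,2-dibromoethenyl)-2,4,5-trimethoxybenzene F5. n-BuLi (2.2 equiv, THF, −78 °C) followed by an aqueous quench comes back to the route at alkyne 9.

Further compounds
F1 | step 4 | 1-(2-hydroxy-3,4,5,6-tetramethoxyphenyl)ethanone | CC(=O)c1c(O)c(OC)c(OC)c(OC)c1OC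
F2 | step 4 | (E)-1-(2-hydroxy-3,4,5,6-tetramethoxyphenyl)-3-(2,4,5-trimethoxyphenyl)prop-2-en-1-one | COc1cc(OC)c(/C=C/C(=O)c2c(O)c(OC)c(OC)c(OC)c2OC)cc1OC
F3 | step 2 | 1,2,3,4-tetramethoxy-5-(methoxymethoxy)benzene | COCOc1cc(OC)c(OC)c(OC)c1OC
F4 | step 2 | 1-iodo-2,3,4,5-tetramethoxy-6-(methoxymethoxy)benzene | COCOc1c(I)c(OC)c(OC)c(OC)c1OC
F5 | step 3 | 1-(2,2-dibromoethenyl)-2,4,5-trimethoxybenzene | COc1cc(OC)c(C=C(Br)Br)cc1OC
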